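**Retrosynthetic overview**

1. The target is a 14-membered macrolide (macrolide numbering: C1 = lactone carbonyl, C13 = ethyl-bearing carbinol carbon). The end game unmasks the C4 diol from an acetonide, oxidises C3, methylenates a C10 ketone and removes a sulfonyl group from C9.
2. Key disconnection C8–C9, which closes the only ring. The ring segment C10(=CH2)–C9H2–C8H(CH3)–C7H=C6(CH3) is a 1,5-diene: C8, its methyl group and the C6=C7 alkene together are the H–Nu adduct of a C6=C7–C8=CH2 1,3-diene, and C9 becomes a carbon acid once the exocyclic methylene on C10 is read as a ketone and C9 carries a sulfone.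
3. The open-chain precursor is the ester of a C1–C8 acid (terminal diene, C2 and C4 set) with a C9–C13 β-keto sulfone alcohol (C13 set).
4. Acid: asymmetric epoxidation of a mono-protected 2-methylidenepropane-1,3-diol sets C4, acetylide opening and carboalumination–vinylation build the E-diene, an Evans aldol sets C2. Alcohol: asymmetric ethylation of a commercial aldehyde ester sets C13, then sulfone acylation of the ester.
5. Ring order: the temporary dioxolane (step 4) first, the 14-membered lactone ring (step 14) second; the dioxolane is opened again in step 19.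

Key step: step 14

Remark: C2 lies between two carbonyl groups in the 3-keto compounds and is assumed to keep the (2R) configuration set in step 8 under the buffered oxidation and the mild acid of the last two steps.

**Route**

Step 1
Reactants: 1 2-methylidenepropane-1,3-diol
Product: 2 2-{[(4-methoxyphenyl)methoxy]methyl}prop-2-en-1-ol
Conditions: NaH (1.0 equiv), 4-methoxybenzyl chloride (0.9 equiv), Bu4NI (cat), THF, 0 → 25 °C
Reagents that add atoms: 4-methoxybenzyl chloride COc1ccc(CCl)cc1
Why: Williamson etherification of the monoalkoxide with a slight deficit of the benzyl chloride gives mainly the monoether of the symmetric diol and creates no stereocentre.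

Step 2
Reactants: 2 2-{[(4-methoxyphenyl)methoxy]methyl}prop-2-en-1-ol
Product: 3 [(2S)-2-{[(4-methoxyphenyl)methoxy]methyl}oxiran-2-yl]methanol
Conditions: Ti(OiPr)4 (10 mol %), L-(+)-diethyl tartrate (12 mol %), t-BuOOH, 4 Å molecular sieves, CH2Cl2, −20 °C
Reagents that add atoms: tert-butyl hydroperoxide CC(C)(C)OO
Why: Sharpless asymmetric epoxidation: the titanium tartrate complex binds the free allylic hydroxyl and with L-(+)-diethyl tartrate delivers oxygen to the alkene face that gives the (S)-epoxide, which fixes the future C4 (the free hydroxymethyl arm becomes the CH2OH group of the target and the PMB-bearing arm becomes C3).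

Step 3
Reactants: 3 [(2S)-2-{[(4-methoxyphenyl)methoxy]methyl}oxiran-2-yl]methanol
Product: 4 (2R)-2-{[(4-methoxyphenyl)methoxy]methyl}pent-4-yne-1,2-diol
Conditions: LiC≡CH·H2NCH2CH2NH2 (3 equiv), DMSO, 20 °C; aq NH4Cl
Reagents that add atoms: lithium acetylide (ethylenediamine complex) [Li]C#C
Why: SN2 opening of the 2,2-disubstituted epoxide by the acetylide at its unsubstituted CH2 terminus leaves the quaternary centre untouched, and the Payne rearrangement that the alkoxide could undergo is degenerate here because it regenerates the same enantiomer.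

Step 4
Reactants: 4 (2R)-2-{[(4-methoxyphenyl)methoxy]methyl}pent-4-yne-1,2-diol
Product: 5 (4S)-4-{[(4-methoxyphenyl)methoxy]methyl}-2,2-dimethyl-4-(prop-2-yn-1-yl)-1,3-dioxolane
Conditions: 2,2-dimethoxypropane, pyridinium p-toluenesulfonate (cat), CH2Cl2, 25 °C
Reagents that add atoms: 2,2-dimethoxypropane COC(C)(C)OC
Why: Acid-catalysed transacetalisation joins the tertiary and the free primary hydroxyl in a five-membered acetonide, the only cyclic acetal possible because the third oxygen is a PMB ether.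

Step 5
Reactants: 5 (4S)-4-{[(4-methoxyphenyl)methoxy]methyl}-2,2-dimethyl-4-(prop-2-yn-1-yl)-1,3-dioxolane
Product: 7 (4S)-4-{[(4-methoxyphenyl)methoxy]methyl}-2,2-dimethyl-4-[(2E)-2-methylpenta-2,4-dien-1-yl]-1,3-dioxolane, via alkenyldimethylalane 6 (not isolated)
Conditions: AlMe3 (3 equiv), Cp2ZrCl2 (0.3 equiv), CH2Cl2, 0 → 25 °C; then CH2=CHBr (3 equiv), ZnCl2 (1 equiv), Pd(PPh3)4 (5 mol %), THF, 25 °C
Reagents that add atoms: trimethylaluminium C[Al](C)C; vinyl bromide C=CBr
Why: Zirconium-catalysed syn-carboalumination of the terminal alkyne places methyl on the internal and aluminium on the terminal carbon, and the palladium-catalysed Negishi coupling of the alkenylalane with vinyl bromide (ZnCl2 as transmetallation shuttle) proceeds with retention to give the E-trisubstituted terminal 1,3-diene.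

Step 6
Reactants: 7 (4S)-4-{[(4-methoxyphenyl)methoxy]methyl}-2,2-dimethyl-4-[(2E)-2-methylpenta-2,4-dien-1-yl]-1,3-dioxolane
Product: 8 {(4S)-2,2-dimethyl-4-[(2E)-2-methylpenta-2,4-dien-1-yl]-1,3-dioxolan-4-yl}methanol
Conditions: DDQ (1.3 equiv), CH2Cl2–pH 7 buffer, 0 °C
Reagents that add atoms: none
Why: Oxidative PMB ether cleavage by DDQ proceeds through the benzylic oxocarbenium ion, which the buffer hydrolyses, and at 0 °C the electron-rich benzyl ether is oxidised much faster than the diene.

Step 7
Reactants: 8 {(4S)-2,2-dimethyl-4-[(2E)-2-methylpenta-2,4-dien-1-yl]-1,3-dioxolan-4-yl}methanol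
Product: 9 (4R)-2,2-dimethyl-4-[(2E)-2-methylpenta-2,4-dien-1-yl]-1,3-dioxolane-4-carbaldehyde
Conditions: Dess–Martin periodinane, NaHCO3, CH2Cl2, 0 → 25 °C
Reagents that add atoms: none
Why: Dess–Martin oxidation of the neopentyl primary alcohol stops at the aldehyde, which has no α-hydrogen and therefore cannot epimerise.

Step 8
Reactants: 9 (4R)-2,2-dimethyl-4-[(2E)-2-methylpenta-2,4-dien-1-yl]-1,3-dioxolane-4-carbaldehyde; 10 (4R)-4-benzyl-3-propanoyl-1,3-oxazolidin-2-one
Product: 12 (4R)-4-benzyl-3-[(2R,3R)-3-{(4R)-2,2-dimethyl-4-[(2E)-2-methylpenta-2,4-dien-1-yl]-1,3-dioxolan-4-yl}-3-hydroxy-2-methylpropanoyl]-1,3-oxazolidin-2-one, via Z-dibutylboron enolate 11 (not isolated)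
Conditions: 10, Bu2BOTf, iPr2NEt, CH2Cl2, 0 °C; then 9, −78 → 0 °C; pH 7 buffer, MeOH, H2O2
Reagents that add atoms: none
Why: Evans syn-aldol reaction: the Z-boron enolate reacts through a chair Zimmerman–Traxler transition state in which the (R)-benzyl auxiliary blocks one enolate face, which sets (2R) and the 2,3-syn carbinol (3R), the latter being oxidised away in step 18.

Step 9
Reactants: 12 (4R)-4-benzyl-3-[(2R,3R)-3-{(4R)-2,2-dimethyl-4-[(2E)-2-methylpenta-2,4-dien-1-yl]-1,3-dioxolan-4-yl}-3-hydroxy-2-methylpropanoyl]-1,3-oxazolidin-2-one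
Product: 13 (4R)-4-benzyl-3-[(2R,3R)-3-{(4R)-2,2-dimethyl-4-[(2E)-2-methylpenta-2,4-dien-1-yl]-1,3-dioxolan-4-yl}-2-methyl-3-[(triethylsilyl)oxy]propanoyl]-1,3-oxazolidin-2-one
Conditions: Et3SiOTf, 2,6-lutidine, CH2Cl2, −78 → 0 °C
Reagents that add atoms: triethylsilyl trifluoromethanesulfonate CC[Si](CC)(CC)OS(=O)(=O)C(F)(F)F
Why: Silylation with the silyl triflate and 2,6-lutidine caps the hindered secondary hydroxyl so that the carboxyl group can later be activated without self-acylation.

Step 10
Reactants: 13 (4R)-4-benzyl-3-[(2R,3R)-3-{(4R)-2,2-dimethyl-4-[(2E)-2-methylpenta-2,4-dien-1-yl]-1,3-dioxolan-4-yl}-2-methyl-3-[(triethylsilyl)oxy]propanoyl]-1,3-oxazolidin-2-one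
Product: 15 (2R,3R)-3-{(4R)-2,2-dimethyl-4-[(2E)-2-methylpenta-2,4-dien-1-yl]-1,3-dioxolan-4-yl}-2-methyl-3-[(triethylsilyl)oxy]propanoic acid, via lithium peroxycarboxylate 14 (not isolated)
Conditions: LiOH, H2O2, THF–H2O, 0 °C; then Na2SO3; then 1 M HCl to pH 4
Reagents that add atoms: hydrogen peroxide (as LiOOH) OO
Why: Lithium hydroperoxide cleavage of the N-acyloxazolidinone attacks the exocyclic imide carbonyl selectively and the sulfite quench reduces the peroxy acid salt, conditions under which C2 is not expected to epimerise.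

Step 11
Reactants: 16 ethyl (2E)-3-methyl-4-oxobut-2-enoate
Product: 17 ethyl (2E,4R)-4-hydroxy-3-methylhex-2-enoate
Conditions: Et2Zn (2 equiv), (+)-MIB [(2R)-3-exo-morpholinoisoborneol] (5 mol %), toluene–hexane, 0 °C; aq NH4Cl
Reagents that add atoms: diethylzinc CC[Zn]CC
Why: Amino-alcohol-catalysed enantioselective addition of diethylzinc to the aldehyde (the enoate is inert to dialkylzinc) sets (13R), (+)-MIB being chosen because (−)-MIB delivers (S)-carbinols from aryl and α-substituted alkenyl aldehydes.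

Step 12
Reactants: 17 ethyl (2E,4R)-4-hydroxy-3-methylhex-2-enoate
Product: 18 (3E,5R)-5-hydroxy-4-methyl-1-(phenylsulfonyl)hept-3-en-2-one
Conditions: PhSO2CH3 (3.3 equiv), n-BuLi (3.2 equiv), THF, −78 °C; then 17, −78 → 0 °C; aq NH4Cl
Reagents that add atoms: methyl phenyl sulfone CS(=O)(=O)c1ccccc1
Why: Claisen-type acylation of the lithiated sulfone by the ethyl ester gives the β-keto sulfone, which is at once deprotonated and so protected from a second addition, the extra carbanion equivalents covering the free hydroxyl and this deprotonation.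

Step 13
Reactants: 15 (2R,3R)-3-{(4R)-2,2-dimethyl-4-[(2E)-2-methylpenta-2,4-dien-1-yl]-1,3-dioxolan-4-yl}-2-methyl-3-[(triethylsilyl)oxy]propanoic acid; 18 (3E,5R)-5-hydroxy-4-methyl-1-(phenylsulfonyl)hept-3-en-2-one
Product: 19 (3R,4E)-4-methyl-6-oxo-7-(phenylsulfonyl)hept-4-en-3-yl (2R,3R)-3-{(4R)-2,2-dimethyl-4-[(2E)-2-methylpenta-2,4-dien-1-yl]-1,3-dioxolan-4-yl}-2-methyl-3-[(triethylsilyl)oxy]propanoate
Conditions: DCC, DMAP, DMAP·HCl, CH2Cl2, 25 °C
Reagents that add atoms: none
Why: Steglich esterification under the proton-buffered Keck conditions acylates the C13 hydroxyl through the acylpyridinium ion without touching its configuration, and the DMAP hydrochloride keeps the β-keto sulfone protonated so that its enol is not acylated.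

Step 14
Reactants: 19 (3R,4E)-4-methyl-6-oxo-7-(phenylsulfonyl)hept-4-en-3-yl (2R,3R)-3-{(4R)-2,2-dimethyl-4-[(2E)-2-methylpenta-2,4-dien-1-yl]-1,3-dioxolan-4-yl}-2-methyl-3-[(triethylsilyl)oxy]propanoate
Product: 20 (2R,3R,4R,6E,8R,11E,13R)-4-hydroxy-4-(hydroxymethyl)-2,6,8,12-tetramethyl-10-oxo-9-(phenylsulfonyl)-3-[(triethylsilyl)oxy]pentadeca-6,11-dien-13-olide as the acetonide of its 4-OH/4-CH2OH diol (both C9 epimers)
Conditions: [Pd(η3-C3H5)((R)-tBu-PHOX)][B(3,5-(CF3)2C6H3)4] (10 mol %), Et3N (1 equiv), CH2Cl2, 0.002 M (slow addition of 19), 25 °C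
Reagents that add atoms: none
Why: Proposed new method: Et3N deprotonates the β-keto sulfone at C9 and the resulting Et3NH+ protonates the zerovalent palladium–PHOX complex to a cationic palladium hydride, which adds across the terminal C8=CH2 bond of the diene (hydrogen to the CH2 carbon, which becomes the C8 methyl group) to give a π-allylpalladium cation over C6–C7–C8, and the sulfonyl enolate carbon C9 then attacks C8 on the face opposite to palladium, forming the C8–C9 bond and returning zerovalent palladium. The closest known reactions are the intermolecular enantioselective palladium–PHOX hydroalkylation of 1,3-dienes with β-dicarbonyl-type carbon acids and the palladium-catalysed macrocyclisation of sulfone-stabilised carbon acids onto π-allyl complexes generated from allylic esters or by hydropalladation of allenes, the new element being a diene as the π-allyl source in a ligand-controlled macrocyclisation. The 14-membered ring closes in the endo mode with respect to the allyl unit (bond to the distal terminus C8, so that C6=C7 remains in the ring as the E alkene), the competing bond to C6 (12-membered ring with a quaternary carbon) being disfavoured by the two carbon substituents on C6. The C8 centre, (8S) in the target and labelled (8R) in 20 only because the sulfonyl-bearing C9 outranks C7, is set by the ligand: the two diastereomeric π-allyl complexes equilibrate by reversible hydropalladation and the chiral P,N ligand decides which is alkylated, the ligand enantiomer being chosen for this sense, while C9 forms as a mixture that step 15 erases. The step needs the palladium hydride to choose the diene over the enone and zerovalent palladium to leave the allylic C13–O ester un-ionised, which the electron-poor β,β-disubstituted enone and the hindered, 2-methyl-substituted allylic carboxylate (a poor leaving group that would in any case return) should secure. C- over O-alkylation follows from the soft sulfonyl enolate and the reversibility of O-allylation, and high dilution favours ring closure over dimerisation.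

Step 15
Reactants: 20 macrocyclic β-keto sulfone (both C9 epimers)
Product: 21 (2R,3R,4R,6E,8S,11E,13R)-4-hydroxy-4-(hydroxymethyl)-2,6,8,12-tetramethyl-10-oxo-3-[(triethylsilyl)oxy]pentadeca-6,11-dien-13-olide as the acetonide of its 4-OH/4-CH2OH diol
Conditions: SmI2 (2.2 equiv), THF, −78 °C; then MeOH
Reagents that add atoms: none
Why: Reductive desulfonylation: electron transfer from SmI2 to the α-sulfonyl ketone expels benzenesulfinate in a fast unimolecular fragmentation that precedes any reduction of the γ-acyloxy enone, and protonation of the samarium enolate at C9 merges both C9 epimers into one ketone while C8 (β to the carbonyl) is untouched.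

Step 16
Reactants: 21 macrocyclic enone
Product: 22 (2R,3R,4R,6E,8S,11E,13R)-4-hydroxy-4-(hydroxymethyl)-2,6,8,12-tetramethyl-10-methylidene-3-[(triethylsilyl)oxy]pentadeca-6,11-dien-13-olide as the acetonide of its 4-OH/4-CH2OH diol
Conditions: Ph3PCH3Br, KN(SiMe3)2, THF, 0 °C; then 21, −78 → 0 °C
Reagents that add atoms: methyltriphenylphosphonium bromide C[P+](c1ccccc1)(c1ccccc1)c1ccccc1.[Br-]
Why: Wittig methylenation with the non-stabilised ylide adds 1,2 to the enone carbonyl to give the cross-conjugated exocyclic diene, while the hindered α-branched lactone carbonyl does not react with the ylide.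

Step 17
Reactants: 22 macrocyclic triene silyl ether
Product: 23 (2R,3R,4R,6E,8S,11E,13R)-3,4-dihydroxy-4-(hydroxymethyl)-2,6,8,12-tetramethyl-10-methylidenepentadeca-6,11-dien-13-olide as the acetonide of its 4-OH/4-CH2OH diol
Conditions: HF·pyridine, pyridine, THF, 0 → 25 °C
Reagents that add atoms: none
Why: Fluoride-mediated desilylation under pyridine-buffered conditions frees the C3 hydroxyl and leaves the acetonide and the lactone untouched.

Step 18
Reactants: 23 3-hydroxy macrolide acetonide
Product: 24 (2R,4R,6E,8S,11E,13R)-4-hydroxy-4-(hydroxymethyl)-2,6,8,12-tetramethyl-10-methylidene-3-oxopentadeca-6,11-dien-13-olide as the acetonide of its 4-OH/4-CH2OH diol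
Conditions: Dess–Martin periodinane, NaHCO3, CH2Cl2, 0 → 25 °C
Reagents that add atoms: none
Why: Dess–Martin oxidation under bicarbonate buffer converts the C3 carbinol into the ketone of the β-keto lactone without base strong enough to enolise C2, the other two hydroxyls being masked in the acetonide.

Step 19
Reactants: 24 3-keto macrolide acetonide
Product: 25 (2R,4R,6E,8S,11E,13R)-4-hydroxy-4-(hydroxymethyl)-2,6,8,12-tetramethyl-10-methylidene-3-oxopentadeca-6,11-dien-13-olide (target)
Conditions: AcOH–H2O–THF, 35 °C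
Reagents that add atoms: none
Why: Acid-catalysed hydrolysis of the terminal dioxolane frees the tertiary and the primary hydroxyl under conditions free of base, so that C2 is not enolised and the lactone is not transesterified.

**Compound list**

1 | 2-methylidenepropane-1,3-diol | C=C(CO)CO | starting material
2 | 2-{[(4-methoxyphenyl)methoxy]methyl}prop-2-en-1-ol | C=C(CO)COCc1ccc(OC)cc1 | intermediate
3 | [(2S)-2-{[(4-methoxyphenyl)methoxy]methyl}oxiran-2-yl]methanol | COc1ccc(COC[C@]2(CO)CO2)cc1 | intermediate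
4 | (2R)-2-{[(4-methoxyphenyl)methoxy]methyl}pent-4-yne-1,2-diol | COc1ccc(COC[C@](O)(CO)CC#C)cc1 | intermediate
5 | (4S)-4-{[(4-methoxyphenyl)methoxy]methyl}-2,2-dimethyl-4-(prop-2-yn-1-yl)-1,3-dioxolane | COc1ccc(COC[C@]2(COC(C)(C)O2)CC#C)cc1 | intermediate
6 | {(1E)-3-[(4S)-4-{[(4-methoxyphenyl)methoxy]methyl}-2,2-dimethyl-1,3-dioxolan-4-yl]-2-methylprop-1-en-1-yl}dimethylalumane | COc1ccc(COC[C@]2(COC(C)(C)O2)C/C(C)=C/[Al](C)C)cc1 | intermediate (not isolated)
7 | (4S)-4-{[(4-methoxyphenyl)methoxy]methyl}-2,2-dimethyl-4-[(2E)-2-methylpenta-2,4-dien-1-yl]-1,3-dioxolane | COc1ccc(COC[C@]2(COC(C)(C)O2)C/C(C)=C/C=C)cc1 | intermediate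
8 | {(4S)-2,2-dimethyl-4-[(2E)-2-methylpenta-2,4-dien-1-yl]-1,3-dioxolan-4-yl}methanol | OC[C@]1(COC(C)(C)O1)C/C(C)=C/C=C | intermediate
9 | (4R)-2,2-dimethyl-4-[(2E)-2-methylpenta-2,4-dien-1-yl]-1,3-dioxolane-4-carbaldehyde | O=C[C@]1(COC(C)(C)O1)C/C(C)=C/C=C | intermediate
10 | (4R)-4-benzyl-3-propanoyl-1,3-oxazolidin-2-one | CCC(=O)N1[C@H](Cc2ccccc2)COC1=O | starting material
11 | (4R)-4-benzyl-3-[(1Z)-1-[(dibutylboranyl)oxy]prop-1-en-1-yl]-1,3-oxazolidin-2-one | CCCCB(CCCC)O/C(=C\C)N1[C@H](Cc2ccccc2)COC1=O | intermediate (not isolated)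
12 | (4R)-4-benzyl-3-[(2R,3R)-3-{(4R)-2,2-dimethyl-4-[(2E)-2-methylpenta-2,4-dien-1-yl]-1,3-dioxolan-4-yl}-3-hydroxy-2-methylpropanoyl]-1,3-oxazolidin-2-one | O=C([C@H](C)[C@@H](O)[C@]1(COC(C)(C)O1)C/C(C)=C/C=C)N1[C@H](Cc2ccccc2)COC1=O | intermediate
13 | (4R)-4-benzyl-3-[(2R,3R)-3-{(4R)-2,2-dimethyl-4-[(2E)-2-methylpenta-2,4-dien-1-yl]-1,3-dioxolan-4-yl}-2-methyl-3-[(triethylsilyl)oxy]propanoyl]-1,3-oxazolidin-2-one | O=C([C@H](C)[C@@H](O[Si](CC)(CC)CC)[C@]1(COC(C)(C)O1)C/C(C)=C/C=C)N1[C@H](Cc2ccccc2)COC1=O | intermediate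
14 | lithium (2R,3R)-3-{(4R)-2,2-dimethyl-4-[(2E)-2-methylpenta-2,4-dien-1-yl]-1,3-dioxolan-4-yl}-2-methyl-3-[(triethylsilyl)oxy]propaneperoxoate | [Li+].[O-]OC(=O)[C@H](C)[C@@H](O[Si](CC)(CC)CC)[C@]1(COC(C)(C)O1)C/C(C)=C/C=C | intermediate (not isolated)
15 | (2R,3R)-3-{(4R)-2,2-dimethyl-4-[(2E)-2-methylpenta-2,4-dien-1-yl]-1,3-dioxolan-4-yl}-2-methyl-3-[(triethylsilyl)oxy]propanoic acid | OC(=O)[C@H](C)[C@@H](O[Si](CC)(CC)CC)[C@]1(COC(C)(C)O1)C/C(C)=C/C=C | intermediate
16 | ethyl (2E)-3-methyl-4-oxobut-2-enoate | CCOC(=O)/C=C(\C)C=O | starting material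
17 | ethyl (2E,4R)-4-hydroxy-3-methylhex-2-enoate | CCOC(=O)/C=C(\C)[C@@H](CC)O | intermediate
18 | (3E,5R)-5-hydroxy-4-methyl-1-(phenylsulfonyl)hept-3-en-2-one | O=C(CS(=O)(=O)c1ccccc1)/C=C(\C)[C@@H](CC)O | intermediate
19 | (3R,4E)-4-methyl-6-oxo-7-(phenylsulfonyl)hept-4-en-3-yl (2R,3R)-3-{(4R)-2,2-dimethyl-4-[(2E)-2-methylpenta-2,4-dien-1-yl]-1,3-dioxolan-4-yl}-2-methyl-3-[(triethylsilyl)oxy]propanoate | O=C(CS(=O)(=O)c1ccccc1)/C=C(\C)[C@@H](CC)OC(=O)[C@H](C)[C@@H](O[Si](CC)(CC)CC)[C@]1(COC(C)(C)O1)C/C(C)=C/C=C | intermediate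
20 | (2R,3R,4R,6E,8R,11E,13R)-4-hydroxy-4-(hydroxymethyl)-2,6,8,12-tetramethyl-10-oxo-9-(phenylsulfonyl)-3-[(triethylsilyl)oxy]pentadeca-6,11-dien-13-olide, acetonide of the 4-OH/4-CH2OH diol, both C9 epimers | O=C1/C=C(\C)[C@@H](CC)OC(=O)[C@H](C)[C@@H](O[Si](CC)(CC)CC)[C@]2(COC(C)(C)O2)C/C(C)=C/[C@@H](C)C1S(=O)(=O)c1ccccc1 | intermediate
21 | (2R,3R,4R,6E,8S,11E,13R)-4-hydroxy-4-(hydroxymethyl)-2,6,8,12-tetramethyl-10-oxo-3-[(triethylsilyl)oxy]pentadeca-6,11-dien-13-olide, acetonide of the 4-OH/4-CH2OH diol | O=C1/C=C(\C)[C@@H](CC)OC(=O)[C@H](C)[C@@H](O[Si](CC)(CC)CC)[C@]2(COC(C)(C)O2)C/C(C)=C/[C@@H](C)C1 | intermediate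
22 | (2R,3R,4R,6E,8S,11E,13R)-4-hydroxy-4-(hydroxymethyl)-2,6,8,12-tetramethyl-10-methylidene-3-[(triethylsilyl)oxy]pentadeca-6,11-dien-13-olide, acetonide of the 4-OH/4-CH2OH diol | C=C1/C=C(\C)[C@@H](CC)OC(=O)[C@H](C)[C@@H](O[Si](CC)(CC)CC)[C@]2(COC(C)(C)O2)C/C(C)=C/[C@@H](C)C1 | intermediate
23 | (2R,3R,4R,6E,8S,11E,13R)-3,4-dihydroxy-4-(hydroxymethyl)-2,6,8,12-tetramethyl-10-methylidenepentadeca-6,11-dien-13-olide, acetonide of the 4-OH/4-CH2OH diol | C=C1/C=C(\C)[C@@H](CC)OC(=O)[C@H](C)[C@@H](O)[C@]2(COC(C)(C)O2)C/C(C)=C/[C@@H](C)C1 | intermediate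
24 | (2R,4R,6E,8S,11E,13R)-4-hydroxy-4-(hydroxymethyl)-2,6,8,12-tetramethyl-10-methylidene-3-oxopentadeca-6,11-dien-13-olide, acetonide of the 4-OH/4-CH2OH diol | C=C1/C=C(\C)[C@@H](CC)OC(=O)[C@H](C)C(=O)[C@]2(COC(C)(C)O2)C/C(C)=C/[C@@H](C)C1 | intermediate
25 | (2R,4R,6E,8S,11E,13R)-4-hydroxy-4-(hydroxymethyl)-2,6,8,12-tetramethyl-10-methylidene-3-oxopentadeca-6,11-dien-13-olide | C=C1/C=C(\C)[C@@H](CC)OC(=O)[C@H](C)C(=O)[C@](O)(CO)C/C(C)=C/[C@@H](C)C1 | target

**Step count and risks**

Total step count: 19. Longest linear sequence: 17 (steps 1–10 and 13–19; steps 11–12 make the second fragment).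

Steps most likely to fail:

Step 14 (macrocyclising hydroalkylation). Ring closure may lose to intermolecular alkylation, the palladium hydride may isomerise the diene or the catalyst may ionise the allylic C13–O ester, and the ligand may fail to override substrate bias at C8. The fallback uses known chemistry and sets out from imide 13 and sulfone alcohol 18. The C8–C9 bond is made first by the known intermolecular palladium–PHOX hydroalkylation of a 1,3-diene with an activated carbon acid (same catalyst, Et3N, CH2Cl2, ordinary concentration), which gives the open-chain hydroxy imide F1. Cleavage of the auxiliary with LiOH/H2O2 gives the seco hydroxy acid F2. Yamaguchi macrolactonisation between the C1 acid and the C13 hydroxyl (2,4,6-trichlorobenzoyl chloride, Et3N, then DMAP, toluene, high dilution) then closes the ring and comes back to the route at 20.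

Step 16 (methylenation). The basic ylide may enolise the ketone toward C9 or deprotonate the vinylogous position C13 instead of adding, which would stall the reaction or erode the C13 configuration. The fallback sets out from 21: addition of Me3SiCH2Li/CeCl3 (THF, −78 °C; weakly basic and selective for the ketone over the lactone) gives the β-hydroxysilane F3 as a mixture of C10 epimers. HF·pyridine then brings about acid-mediated Peterson elimination and removes the triethylsilyl group in the same operation, which comes back to the route at 23.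

Step 19 (acetonide hydrolysis). Under acid the freed C4 hydroxyl may attack C1 (translactonisation to a five-membered lactone with opening of the macrocycle), or C2 may epimerise through the enol of the β-keto lactone. The fallback sets out from 23 and removes the acetonide before C3 is oxidised (AcOH–H2O–THF), giving the triol F4. Selective silylation of the primary hydroxyl (TBSCl, imidazole, CH2Cl2, 0 °C) gives the silyl ether F5. Dess–Martin oxidation of C3 (the tertiary hydroxyl is inert) gives the keto silyl ether F6. Pyridine-buffered HF·pyridine is then a near-neutral last step that comes back to the route at 25.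

**Further compounds**

F1 | step 14 | (4R)-4-benzyl-1,3-oxazolidin-2-one imide of seco acid F2 (C8–C9 bond formed, 13-OH free, both C9 epimers) | O=C([C@H](C)[C@@H](O[Si](CC)(CC)CC)[C@]1(COC(C)(C)O1)C/C(C)=C/[C@@H](C)C(C(=O)/C=C(\C)[C@@H](CC)O)S(=O)(=O)c1ccccc1)N1[C@H](Cc2ccccc2)COC1=O
F2 | step 14 | (2R,3R,4R,6E,8R,11E,13R)-4,13-dihydroxy-4-(hydroxymethyl)-2,6,8,12-tetramethyl-10-oxo-9-(phenylsulfonyl)-3-[(triethylsilyl)oxy]pentadeca-6,11-dienoic acid, acetonide of the 4-OH/4-CH2OH diol, both C9 epimers | OC(=O)[C@H](C)[C@@H](O[Si](CC)(CC)CC)[C@]1(COC(C)(C)O1)C/C(C)=C/[C@@H](C)C(C(=O)/C=C(\C)[C@@H](CC)O)S(=O)(=O)c1ccccc1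
F3 | step 16 | 10-hydroxy-10-[(trimethylsilyl)methyl] adduct of 21 (both C10 epimers) | C[Si](C)(C)CC1(O)/C=C(\C)[C@@H](CC)OC(=O)[C@H](C)[C@@H](O[Si](CC)(CC)CC)[C@]2(COC(C)(C)O2)C/C(C)=C/[C@@H](C)C1
F4 | step 19 | (2R,3R,4R,6E,8S,11E,13R)-3,4-dihydroxy-4-(hydroxymethyl)-2,6,8,12-tetramethyl-10-methylidenepentadeca-6,11-dien-13-olide | C=C1/C=C(\C)[C@@H](CC)OC(=O)[C@H](C)[C@@H](O)[C@](O)(CO)C/C(C)=C/[C@@H](C)C1
F5 | step 19 | tert-butyldimethylsilyl ether of F4 at the primary hydroxyl | C=C1/C=C(\C)[C@@H](CC)OC(=O)[C@H](C)[C@@H](O)[C@](O)(CO[Si](C)(C)C(C)(C)C)C/C(C)=C/[C@@H](C)C1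
F6 | step 19 | tert-butyldimethylsilyl ether of 25 at the primary hydroxyl | C=C1/C=C(\C)[C@@H](CC)OC(=O)[C@H](C)C(=O)[C@](O)(CO[Si](C)(C)C(C)(C)C)C/C(C)=C/[C@@H](C)C1
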